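## Retrosynthetic overview

1. Feature used: C1(OH)–C6(=O) is an α-ketol on a six-membered ring whose other four carbons (C2–C5) sit at the diene oxidation level, so the carbocycle is a catechol (ortho-quinone) in disguise. A ketal at C6 places two oxygens next to the C1 carbonyl, where they can chelate magnesium.
2. Endgame: target ⇒ C6 ketal hydrolysis and C2 acetylation ⇒ trans C2/C3 oxygenation by OH-directed epoxidation of C2=C3 and SN2 opening at allylic C3 by benzoate.
3. Key disconnection: the C1–C7 bond, made by adding a hydroxymethyl-anion equivalent to the C1 carbonyl of a chiral ortho-quinone monoketal generated by oxidative dearomatisation of a catechol mono-ether.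
4. Rings: the carbocycle is never built; it is the benzene ring of iodide 2. The only ring formed is the temporary dioxolane (step 3), which masks C6, blocks rearomatisation and carries the chirality; it is removed in step 9.
5. Stereochemistry: C1 is set by the C2-symmetric auxiliary in the key step; C2 and C3 are relayed from C1.

Key step: step 3

Remark (assumption on the chemistry): ring atoms are numbered as in the target (C1 quaternary carbinol, C2 OAc, C3 OBz, C4=C5, C6 ketone, C7 exocyclic CH2); the facial sense of the addition in step 3 is taken from the chelate model given there and is not established for this substrate; the CIP descriptor at this carbon changes along the route (S in 8, R in 9 and 10, S from 11 on) through priority changes only.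

## Route

Step 1
Reactants: 1 (2R,3R)-1,4-dimethoxybutane-2,3-diol; 2 1-(benzyloxy)-2-iodobenzene
Product: 3 (2R,3R)-3-[2-(benzyloxy)phenoxy]-1,4-dimethoxybutan-2-ol
Conditions: CuI (10 mol%), 3,4,7,8-tetramethyl-1,10-phenanthroline (20 mol%), Cs2CO3, toluene, 110 °C (1 in threefold excess, recovered)
Reagents that add atoms: none
Why: Ullmann-type copper-catalysed C–O coupling of an aryl iodide with a secondary alcohol; no C–O bond of the diol is broken, so both stereocentres are retained, and the two hydroxyls of the C2-symmetric diol are equivalent, so only double arylation has to be suppressed by the excess.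

Step 2
Reactants: 3 (2R,3R)-3-[2-(benzyloxy)phenoxy]-1,4-dimethoxybutan-2-ol
Product: 4 2-{[(2R,3R)-3-hydroxy-1,4-dimethoxybutan-2-yl]oxy}phenol
Conditions: H2 (1 atm), 10% Pd/C, EtOAc, rt
Reagents that add atoms: none
Why: Hydrogenolysis of the benzyl aryl ether; the alkyl ethers, the alkyl aryl ether and the secondary alcohol are inert.

Step 3
Reactants: 4 2-{[(2R,3R)-3-hydroxy-1,4-dimethoxybutan-2-yl]oxy}phenol; 5 (chloromethyl)dimethyl(propan-2-yloxy)silane
Product: 8 (2R,3R,6S)-6-{[dimethyl(propan-2-yloxy)silyl]methyl}-2,3-bis(methoxymethyl)-1,4-dioxaspiro[4.5]deca-7,9-dien-6-ol, via silylmethyl Grignard reagent 6 (not isolated), via spiroketal dienone 7 (not isolated)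
Conditions: (a) 5, Mg, THF, 40 °C; (b) 4, PhI(OAc)2, CH2Cl2, −40 °C, cold filtration through basic Al2O3; (c) solution of 7 added to 6 (3 equiv), THF, −78 °C; aq. NH4Cl/NH3 (pH 8)
Reagents that add atoms: none
Why: PhI(OAc)2 binds the phenol oxygen of 4 and the tethered secondary hydroxyl attacks the ring carbon that carries the ether oxygen (5-exo-trig, closing the temporary dioxolane), which dearomatises the flat catechol ether to the ortho-quinone monoketal 7; this is the known iodane-mediated spiroketalising dearomatisation of 2-(hydroxyalkoxy)phenols. The C1 carbonyl of 7 then takes up the Tamao hydroxymethyl-anion equivalent 6 in a 1,2-Grignard addition that forms the C1–C7 bond; the closest precedents are Grignard additions to chiral ortho-quinone monoketals and chelation-controlled additions to α-keto acetals of 1,4-di-O-methylthreitol. Magnesium is expected to be held by the carbonyl oxygen, by the ketal oxygen whose neighbouring CH2OMe arm points toward the carbonyl, and by that methoxy group, so that the other ketal oxygen turns pseudo-axial and the CH2 group enters anti to it (Cram-chelate sense); with the (2R,3R)-auxiliary this should place the C1–O bond on the face required for the target. C1 is the only new stereocentre (the spiro carbon is not stereogenic because the diol is C2-symmetric) and it is controlled by the auxiliary alone. The step needs 1,2- over 1,4-/1,6-addition (hard chelated Grignard at −78 °C; 7 cannot enolise), facial control (the tridentate chelate), and addition faster than Diels–Alder dimerisation of 7 (7 is made and consumed cold and dilute without isolation). The magnesium alkoxide of 8 should not undergo Peterson elimination, and the mildly basic work-up protects the acid-labile dienyl carbinol.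

Step 4
Reactants: 8 (2R,3R,6S)-6-{[dimethyl(propan-2-yloxy)silyl]methyl}-2,3-bis(methoxymethyl)-1,4-dioxaspiro[4.5]deca-7,9-dien-6-ol
Product: 9 (2R,3R,6R)-6-(hydroxymethyl)-2,3-bis(methoxymethyl)-1,4-dioxaspiro[4.5]deca-7,9-dien-6-ol
Conditions: crude 8, 30% H2O2, KF, KHCO3, THF/MeOH, rt
Reagents that add atoms: hydrogen peroxide, OO
Why: Tamao oxidation: the fluoride-activated alkoxysilane migrates its CH2 carbon from silicon to peroxide oxygen, turning Si–CH2 into CH2–OH without touching C1, the diene or the ketal under these buffered basic conditions.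

Step 5
Reactants: 9 (2R,3R,6R)-6-(hydroxymethyl)-2,3-bis(methoxymethyl)-1,4-dioxaspiro[4.5]deca-7,9-dien-6-ol
Product: 10 [(2R,3R,6R)-6-hydroxy-2,3-bis(methoxymethyl)-1,4-dioxaspiro[4.5]deca-7,9-dien-6-yl]methyl benzoate
Conditions: BzCl (1.1 equiv), pyridine, CH2Cl2, −20 → 0 °C
Reagents that add atoms: benzoyl chloride, O=C(Cl)c1ccccc1
Why: Selective acylation of the primary hydroxyl over the hindered tertiary dienylic one; it also removes the CH2OH group as a competing director for step 6.

Step 6
Reactants: 10 [(2R,3R,6R)-6-hydroxy-2,3-bis(methoxymethyl)-1,4-dioxaspiro[4.5]deca-7,9-dien-6-yl]methyl benzoate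
Product: 11 [(2R,3R,6S,7S,8S)-7,8-epoxy-6-hydroxy-2,3-bis(methoxymethyl)-1,4-dioxaspiro[4.5]dec-9-en-6-yl]methyl benzoate (C2–C3 epoxide cis to the C1–OH)
Conditions: VO(acac)2 (5 mol%), t-BuOOH (in decane), CH2Cl2, 0 °C
Reagents that add atoms: tert-butyl hydroperoxide, CC(C)(C)OO
Why: Vanadium-catalysed hydroxyl-directed epoxidation: the vanadium-bound C1 alkoxide delivers the peroxide oxygen to the allylic C2=C3 bond on its own face, which sets C2 and C3, while the homoallylic C4=C5 bond next to the ketal should react more slowly.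

Step 7
Reactants: 11 [(2R,3R,6S,7S,8S)-7,8-epoxy-6-hydroxy-2,3-bis(methoxymethyl)-1,4-dioxaspiro[4.5]dec-9-en-6-yl]methyl benzoate
Product: 12 [(2R,3R,6S,7S,8R)-8-(benzoyloxy)-6,7-dihydroxy-2,3-bis(methoxymethyl)-1,4-dioxaspiro[4.5]dec-9-en-6-yl]methyl benzoate
Conditions: PhCO2H, Ti(Oi-Pr)4, CH2Cl2, 0 °C → rt
Reagents that add atoms: benzoic acid, OC(=O)c1ccccc1
Why: Titanium-mediated opening of a 2,3-epoxy alcohol by a carboxylic acid: benzoate attacks C3, the position favoured both by the epoxy-alkoxide titanium chelate and by allylic activation, in an SN2 sense with inversion, leaving the C2–OH cis to the C1–OH and the C3 benzoate trans to it.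

Step 8
Reactants: 12 [(2R,3R,6S,7S,8R)-8-(benzoyloxy)-6,7-dihydroxy-2,3-bis(methoxymethyl)-1,4-dioxaspiro[4.5]dec-9-en-6-yl]methyl benzoate
Product: 13 [(2R,3R,6S,7S,8R)-7-(acetyloxy)-8-(benzoyloxy)-6-hydroxy-2,3-bis(methoxymethyl)-1,4-dioxaspiro[4.5]dec-9-en-6-yl]methyl benzoate
Conditions: Ac2O (1.2 equiv), pyridine, DMAP (cat.), CH2Cl2, 0 °C
Reagents that add atoms: acetic anhydride, CC(=O)OC(C)=O
Why: Acetylation of the only secondary hydroxyl; the tertiary C1–OH, flanked by the ketal and the quaternary centre, should be much slower with limited anhydride at 0 °C.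

Step 9
Reactants: 13 [(2R,3R,6S,7S,8R)-7-(acetyloxy)-8-(benzoyloxy)-6-hydroxy-2,3-bis(methoxymethyl)-1,4-dioxaspiro[4.5]dec-9-en-6-yl]methyl benzoate
Product: 14 2-O-acetylzeylenone, [(1S,5R,6S)-6-(acetyloxy)-5-(benzoyloxy)-1-hydroxy-2-oxocyclohex-3-en-1-yl]methyl benzoate
Conditions: TFA/H2O (9:1), CH2Cl2, 0 °C → rt
Reagents that add atoms: water, O
Why: Acid hydrolysis of the allylic ketal through a vinyl-stabilised oxocarbenium ion releases the C6 ketone, now conjugated with C4=C5, and returns diol 1; the esters should survive cold aqueous acid, and no stereocentre can epimerise because C1 is quaternary.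

## Compound list

1 | (2R,3R)-1,4-dimethoxybutane-2,3-diol | COC[C@@H](O)[C@H](O)COC | starting material
2 | 1-(benzyloxy)-2-iodobenzene | Ic1ccccc1OCc1ccccc1 | starting material
3 | (2R,3R)-3-[2-(benzyloxy)phenoxy]-1,4-dimethoxybutan-2-ol | COC[C@@H](Oc1ccccc1OCc1ccccc1)[C@H](O)COC | intermediate
4 | 2-{[(2R,3R)-3-hydroxy-1,4-dimethoxybutan-2-yl]oxy}phenol | COC[C@@H](Oc1ccccc1O)[C@H](O)COC | intermediate
5 | (chloromethyl)dimethyl(propan-2-yloxy)silane | CC(C)O[Si](C)(C)CCl | starting material
6 | {[dimethyl(propan-2-yloxy)silyl]methyl}magnesium chloride | CC(C)O[Si](C)(C)C[Mg]Cl | intermediate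
7 | (2R,3R)-2,3-bis(methoxymethyl)-1,4-dioxaspiro[4.5]deca-7,9-dien-6-one | O=C1C=CC=CC12O[C@H](COC)[C@@H](COC)O2 | intermediate
8 | (2R,3R,6S)-6-{[dimethyl(propan-2-yloxy)silyl]methyl}-2,3-bis(methoxymethyl)-1,4-dioxaspiro[4.5]deca-7,9-dien-6-ol | C1=CC=CC2(O[C@H](COC)[C@@H](COC)O2)[C@]1(O)C[Si](C)(C)OC(C)C | intermediate
9 | (2R,3R,6R)-6-(hydroxymethyl)-2,3-bis(methoxymethyl)-1,4-dioxaspiro[4.5]deca-7,9-dien-6-ol | C1=CC=CC2(O[C@H](COC)[C@@H](COC)O2)[C@]1(O)CO | intermediate
10 | [(2R,3R,6R)-6-hydroxy-2,3-bis(methoxymethyl)-1,4-dioxaspiro[4.5]deca-7,9-dien-6-yl]methyl benzoate | C1=CC=CC2(O[C@H](COC)[C@@H](COC)O2)[C@]1(O)COC(=O)c1ccccc1 | intermediate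
11 | [(2R,3R,6S,7S,8S)-7,8-epoxy-6-hydroxy-2,3-bis(methoxymethyl)-1,4-dioxaspiro[4.5]dec-9-en-6-yl]methyl benzoate | O1[C@H]2[C@@H]1C=CC3(O[C@H](COC)[C@@H](COC)O3)[C@]2(O)COC(=O)c1ccccc1 | intermediate
12 | [(2R,3R,6S,7S,8R)-8-(benzoyloxy)-6,7-dihydroxy-2,3-bis(methoxymethyl)-1,4-dioxaspiro[4.5]dec-9-en-6-yl]methyl benzoate | O[C@H]1[C@H](OC(=O)c2ccccc2)C=CC3(O[C@H](COC)[C@@H](COC)O3)[C@]1(O)COC(=O)c1ccccc1 | intermediate
13 | [(2R,3R,6S,7S,8R)-7-(acetyloxy)-8-(benzoyloxy)-6-hydroxy-2,3-bis(methoxymethyl)-1,4-dioxaspiro[4.5]dec-9-en-6-yl]methyl benzoate | CC(=O)O[C@H]1[C@H](OC(=O)c2ccccc2)C=CC3(O[C@H](COC)[C@@H](COC)O3)[C@]1(O)COC(=O)c1ccccc1 | intermediate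
14 | 2-O-acetylzeylenone, [(1S,5R,6S)-6-(acetyloxy)-5-(benzoyloxy)-1-hydroxy-2-oxocyclohex-3-en-1-yl]methyl benzoate | CC(=O)O[C@H]1[C@H](OC(=O)c2ccccc2)C=CC(=O)[C@]1(O)COC(=O)c1ccccc1 | target

## Step count and risks

Total step count: 9 (the Grignard reagent 6 is made within step 3).
Longest linear sequence: 9 steps, from 1 and 2 to 14.

Steps most likely to fail:

Step 3. Chelation may be incomplete on the rigid spiro-fused dienone, giving poor facial selectivity; the dienone may dimerise by [4+2] cycloaddition if addition is slow; the adduct may lose silanol in a Peterson-type elimination during work-up. The fallback sets out from phenol 4 and comes back at benzoate 10. The cold solution of dienone 7 is generated from 4 as before and treated with dimethylsulfonium methylide (Me3S+ I−, n-BuLi, THF, −78 → −20 °C). This fast, non-chelating Corey–Chaykovsky epoxidation forms the same C1–C7 bond and should give the dispiro epoxide F1. Because the auxiliary is enantiopure, the two C1 epimers are diastereomers and would be separated by chromatography. The required epimer is then opened at its CH2 terminus with caesium benzoate and benzoic acid (DMF, 50 °C), which should give 10 directly and bypass 8 and 9.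

Step 7. Benzoate may attack C5 in an SN2' sense, the neighbouring primary benzoate carbonyl may participate at C2, or partial ionisation at allylic C3 may erode the inversion. The fallback sets out from dienol 10 and comes back at diol 12, bypassing epoxide 11. Hydroxyl-directed dihydroxylation of C2=C3 (OsO4·TMEDA, CH2Cl2, −78 °C; aq. NaHSO3) syn to the C1–OH should give the all-cis triol F2. A Mitsunobu reaction (PPh3, DIAD, PhCO2H, THF, 0 °C) then esterifies the more reactive allylic C3–OH with inversion, which should give 12.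

Step 9. Hydrolysis of a ketal flanked by the electron-poor quaternary carbinol may be slow, and the forcing acid then needed may cause acetyl migration or loss of the allylic benzoate followed by aromatisation. The fallback sets out from diol 12 and comes back at 14; it changes the order of the endgame so that no acetate is exposed to the unmasking. Ketal 12 is cleaved first (PPTS, acetone/H2O, 50 °C, or the aqueous TFA of step 9) to give zeylenone F3. Selective acetylation of its secondary C2–OH (Ac2O, pyridine, 0 °C) then gives 14.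

Further compounds
F1 | step 3 | (6R,7R)-6,7-bis(methoxymethyl)-1,5,8-trioxadispiro[2.0.4.4]dodeca-9,11-diene, the spiro-oxirane of 7 at C1 with the oxirane oxygen on the face of the C1–OH in 10 | C1=CC=CC2(O[C@H](COC)[C@@H](COC)O2)[C@]13CO3
F2 | step 7 | [(2R,3R,6S,7S,8S)-6,7,8-trihydroxy-2,3-bis(methoxymethyl)-1,4-dioxaspiro[4.5]dec-9-en-6-yl]methyl benzoate | O[C@H]1[C@@H](O)C=CC3(O[C@H](COC)[C@@H](COC)O3)[C@]1(O)COC(=O)c1ccccc1
F3 | step 9 | zeylenone, [(1S,5R,6S)-5-(benzoyloxy)-1,6-dihydroxy-2-oxocyclohex-3-en-1-yl]methyl benzoate | O[C@H]1[C@H](OC(=O)c2ccccc2)C=CC(=O)[C@]1(O)COC(=O)c1ccccc1
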